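Ring A, the benzene ring of the 7-methoxycoumarin half, is substituted at every carbon except C6. Its sequence C8 (aryl), C8a (oxygen), C4a (bearing C4, a carboxyl carbon), C5 (methyl) is read as C3–C6 of a 2-pyrone, and C6–C7(OMe) as methoxyethyne. The route rests on cutting C5–C6 and C7–C8. One cycloaddition with loss of CO2 converts a 3-aryl-2-pyrone-5-carboxylate into the complete ring A, with regiochemistry and biaryl axis included. The precursor already carries the finished 7'-O-benzyl coumarin (ring B half) on pyrone C3. Its C4 oxygen is masked as an acetate so that the diene stays electron-poor.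

Key step: step 9

Numbering used: coumarin numbering. Unprimed is the 7-methoxy half (benzene ring A, joined at C8). Primed is the 7-hydroxy half (benzene ring B, joined at C6').
Assumption: the target SMILES carries no axial descriptor, so the hindered C8–C6' biaryl is made as the racemate and no step has to control the axis.

Step 1
Reactants: 1 methyl acetoacetate; 2 malonyl dichloride
Product: 3 methyl 4-hydroxy-6-methyl-2-oxo-2H-pyran-5-carboxylate
Conditions: 1 (slight excess), ClCH2CH2Cl, 0 → 60 °C, N2 sweep to carry off HCl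
Reagents that add atoms: none
Why: Malonyl dichloride acylates the active methylene carbon and then the ketone enol oxygen of the β-keto ester (C,O-bisacylation/cyclocondensation, the standard entry to 4-hydroxy-2-pyrone-5-carboxylates), and loss of two HCl makes the closure irreversible.

Step 2
Reactants: 4 methyl 2,4-dihydroxy-6-methylbenzoate (methyl orsellinate)
Product: 5 methyl 4-(benzyloxy)-2-hydroxy-6-methylbenzoate
Conditions: BnBr (1.05 equiv), K2CO3 (1.1 equiv), acetone, reflux
Reagents that add atoms: benzyl bromide, BrCc1ccccc1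
Why: Williamson ether synthesis in which the 2-OH, locked in a hydrogen bond to the ester carbonyl, stays inert while the freer and more acidic 4-OH is alkylated.

Step 3
Reactants: 5 methyl 4-(benzyloxy)-2-hydroxy-6-methylbenzoate
Product: 6 methyl 4-(benzyloxy)-6-hydroxy-3-iodo-2-methylbenzoate (iodine between the methyl and the benzyloxy group)
Conditions: NIS (1.05 equiv), CF3CO2H (0.2 equiv), MeCN, 0 °C → rt, dark
Reagents that add atoms: N-iodosuccinimide, O=C1CCC(=O)N1I
Why: Electrophilic aromatic iodination should go para to the free phenol and ortho to the benzyloxy group because the only other open site is wedged between two oxygens, and iodinating before the lactone exists avoids the competing C3' and C8' positions of a 4-methoxycoumarin.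

Step 4
Reactants: 6 methyl 4-(benzyloxy)-6-hydroxy-3-iodo-2-methylbenzoate
Product: 8 7-(benzyloxy)-6-iodo-4-methoxy-5-methyl-2H-chromen-2-one, via acyl ylide 7 (not isolated)
Conditions: Ph3P=C=C=O (1.3 equiv), toluene, reflux
Reagents that add atoms: ketenylidenetriphenylphosphorane, O=C=C=P(c1ccccc1)(c1ccccc1)c1ccccc1
Why: The phenol adds to the cumulated ylide to give stabilised acyl ylide 7, whose intramolecular Wittig olefination of the adjacent ester carbonyl closes the lactone and keeps the ester OMe as the 4'-methoxy group, a known annulation of methyl salicylates.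

Step 5
Reactants: 8 7-(benzyloxy)-6-iodo-4-methoxy-5-methyl-2H-chromen-2-one
Product: 9 7-(benzyloxy)-4-methoxy-5-methyl-6-(tributylstannyl)-2H-chromen-2-one
Conditions: (Bu3Sn)2 (1.5 equiv), Pd(PPh3)4 (5 mol%), toluene, 110 °C
Reagents that add atoms: hexabutyldistannane, CCCC[Sn](CCCC)(CCCC)[Sn](CCCC)(CCCC)CCCC
Why: Palladium-catalysed stannylation of an aryl iodide by a distannane (oxidative addition to zerovalent palladium, Sn–Sn transmetallation, reductive elimination) runs without base or nucleophile, so lactone, enol ether and benzyl ether are left alone.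

Step 6
Reactants: 9 7-(benzyloxy)-4-methoxy-5-methyl-6-(tributylstannyl)-2H-chromen-2-one; 3 methyl 4-hydroxy-6-methyl-2-oxo-2H-pyran-5-carboxylate
Product: 11 methyl 3-[7-(benzyloxy)-4-methoxy-5-methyl-2-oxo-2H-chromen-6-yl]-4-hydroxy-6-methyl-2-oxo-2H-pyran-5-carboxylate, via aryllead triacetate 10 (not isolated)
Conditions: Pb(OAc)4 (1.0 equiv), Hg(OAc)2 (10 mol%), CHCl3, 40 °C; then 3 (0.9 equiv), pyridine (3 equiv), 60 °C
Reagents that add atoms: lead tetraacetate, CC(=O)O[Pb](OC(C)=O)(OC(C)=O)OC(C)=O (its atoms stay only in 10, none in 11)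
Why: Mercury-catalysed tin–lead exchange gives aryllead triacetate 10, and in the Pinhey arylation the pyrone enolate binds to tetravalent lead and ligand coupling forges the pyrone C3–C6' bond, a reaction established for 4-hydroxycoumarins and related cyclic β-dicarbonyl enols that is not slowed by two ortho substituents on the aryl group.

Step 7
Reactants: 11 methyl 3-[7-(benzyloxy)-4-methoxy-5-methyl-2-oxo-2H-chromen-6-yl]-4-hydroxy-6-methyl-2-oxo-2H-pyran-5-carboxylate
Product: 12 methyl 4-acetoxy-3-[7-(benzyloxy)-4-methoxy-5-methyl-2-oxo-2H-chromen-6-yl]-6-methyl-2-oxo-2H-pyran-5-carboxylate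
Conditions: Ac2O (1.5 equiv), pyridine, CH2Cl2, 0 °C → rt
Reagents that add atoms: acetic anhydride, CC(=O)OC(C)=O
Why: O-Acylation of a vinylogous carboxylic acid whose C3 already carries the aryl group, so no C-acyl isomer can arise, and the acetate replaces a donor oxygen by a weakly withdrawing one, which lowers the diene LUMO for step 9 and hides the acidic OH from the ynol ether.

Step 8
Reactants: 13 chloroacetaldehyde dimethyl acetal (2-chloro-1,1-dimethoxyethane)
Product: 15 methoxyethyne, via sodium methoxyethynide 14 (not isolated)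
Conditions: NaNH2 (3.2 equiv), liquid NH3, −33 °C; evaporate NH3; cold saturated aq NaCl, −20 °C; distil into cold toluene
Reagents that add atoms: sodium amide, [Na+].[NH2-] (sodium stays only in 14, none in 15)
Why: Two successive base-induced eliminations (MeOH, then HCl) followed by deprotonation to acetylide 14 are the standard preparation of alkoxyalkynes from chloroacetaldehyde acetals, and a cold aqueous quench with distillation should deliver the volatile ynol ether as a toluene stock solution.

Step 9
Reactants: 12 methyl 4-acetoxy-3-[7-(benzyloxy)-4-methoxy-5-methyl-2-oxo-2H-chromen-6-yl]-6-methyl-2-oxo-2H-pyran-5-carboxylate; 15 methoxyethyne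
Product: 17 methyl 2-acetoxy-3-[7-(benzyloxy)-4-methoxy-5-methyl-2-oxo-2H-chromen-6-yl]-4-methoxy-6-methylbenzoate, via bridged lactone 16 (not isolated)
Conditions: 15 (about 15 equiv, toluene stock solution), BHT (1 mol%), sealed pressure vessel, 120 °C
Reagents that add atoms: none
Why: Inverse-electron-demand Diels–Alder reaction: the pyrone diene C3–C6, depleted by the lactone carbonyl, the C5 ester and the non-donating 4-acetoxy group, adds the electron-rich triple bond of 15 in a concerted but asynchronous [4+2] step to give bridged lactone 16, which ejects CO2 by retro-[4+2] under the same conditions. The closest known reaction type is the benzannulation of 2-pyrone-5-carboxylates (coumalates, isodehydroacetates) by ynamines, ketene acetals and alkoxyalkynes. Ring A is closed by this intermolecular [4+2] cycloaddition, which makes C5–C6 and C7–C8, and the CO2 loss alone brings it to the arene level, so no separate dehydrogenation is needed. The two bridgehead centres of 16 disappear with the CO2 and the axis is taken over from 12 as the racemate, so nothing stereochemical has to be controlled. Regioselectivity is needed and comes from polarity matching: the unsubstituted, electron-rich alkyne carbon of 15 attacks pyrone C6, which is β to the ester carbonyl and δ to the lactone carbonyl, so the methoxy-bearing carbon ends up on the aryl-substituted C3. Chemoselectivity is secured because the lactone ring of the coumarin unit would have to give up benzene aromaticity to react as a diene and stays out, while the slim, linear dienophile, which has no β-hydrogen for retro-ene decay to ketene, suits the two fully substituted diene termini and the heating they demand.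

Step 10
Reactants: 17 methyl 2-acetoxy-3-[7-(benzyloxy)-4-methoxy-5-methyl-2-oxo-2H-chromen-6-yl]-4-methoxy-6-methylbenzoate
Product: 18 methyl 3-[7-(benzyloxy)-4-methoxy-5-methyl-2-oxo-2H-chromen-6-yl]-2-hydroxy-4-methoxy-6-methylbenzoate
Conditions: K2CO3 (0.2 equiv), MeOH/CH2Cl2, 0 °C → rt
Reagents that add atoms: none
Why: Base-catalysed transesterification cleaves the aryl acetate far faster than the doubly ortho-substituted methyl benzoate or the vinylogous-carbonate lactone, for both of which attack by methoxide is in any case degenerate or reversible.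

Step 11
Reactants: 18 methyl 3-[7-(benzyloxy)-4-methoxy-5-methyl-2-oxo-2H-chromen-6-yl]-2-hydroxy-4-methoxy-6-methylbenzoate
Product: 20 7'-(benzyloxy)-4,4',7-trimethoxy-5,5'-dimethyl-2H,2'H-[8,6'-bichromene]-2,2'-dione, via acyl ylide 19 (not isolated)
Conditions: Ph3P=C=C=O (1.5 equiv), toluene, reflux
Reagents that add atoms: ketenylidenetriphenylphosphorane, O=C=C=P(c1ccccc1)(c1ccccc1)c1ccccc1
Why: The same phenol addition/intramolecular Wittig annulation as in step 4, which tolerates a biaryl axis ortho to the phenol, turns the salicylate into the second 4-methoxycoumarin and so supplies C2, C3 and the 4-OMe group.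

Step 12
Reactants: 20 7'-(benzyloxy)-4,4',7-trimethoxy-5,5'-dimethyl-2H,2'H-[8,6'-bichromene]-2,2'-dione
Product: 21 7'-hydroxy-4,4',7-trimethoxy-5,5'-dimethyl-2H,2'H-[8,6'-bichromene]-2,2'-dione (target)
Conditions: H2 (1 atm), 10% Pd/C, EtOAc/MeOH, rt
Reagents that add atoms: none
Why: Catalytic hydrogenolysis of the benzyl aryl ether, during which the trisubstituted, methoxy-bearing C3=C4 bonds of both lactone rings should resist hydrogenation at atmospheric pressure.

Compound list
1 | methyl acetoacetate | COC(=O)CC(C)=O | starting material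
2 | malonyl dichloride | ClC(=O)CC(Cl)=O | starting material
3 | methyl 4-hydroxy-6-methyl-2-oxo-2H-pyran-5-carboxylate | COC(=O)c1c(O)cc(=O)oc1C | intermediate
4 | methyl 2,4-dihydroxy-6-methylbenzoate (methyl orsellinate) | COC(=O)c1c(C)cc(O)cc1O | starting material
5 | methyl 4-(benzyloxy)-2-hydroxy-6-methylbenzoate | COC(=O)c1c(C)cc(OCc2ccccc2)cc1O | intermediate
6 | methyl 4-(benzyloxy)-6-hydroxy-3-iodo-2-methylbenzoate | COC(=O)c1c(C)c(I)c(OCc2ccccc2)cc1O | intermediate
7 | methyl 4-(benzyloxy)-3-iodo-2-methyl-6-{[(triphenylphosphoranylidene)acetyl]oxy}benzoate (acyl ylide, not isolated) | COC(=O)c1c(C)c(I)c(OCc2ccccc2)cc1OC(=O)C=P(c1ccccc1)(c1ccccc1)c1ccccc1 | intermediate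
8 | 7-(benzyloxy)-6-iodo-4-methoxy-5-methyl-2H-chromen-2-one | COc1cc(=O)oc2cc(OCc3ccccc3)c(I)c(C)c12 | intermediate
9 | 7-(benzyloxy)-4-methoxy-5-methyl-6-(tributylstannyl)-2H-chromen-2-one | CCCC[Sn](CCCC)(CCCC)c1c(OCc2ccccc2)cc2oc(=O)cc(OC)c2c1C | intermediate
10 | [7-(benzyloxy)-4-methoxy-5-methyl-2-oxo-2H-chromen-6-yl]lead triacetate (not isolated) | CC(=O)O[Pb](OC(C)=O)(OC(C)=O)c1c(OCc2ccccc2)cc2oc(=O)cc(OC)c2c1C | intermediate
11 | methyl 3-[7-(benzyloxy)-4-methoxy-5-methyl-2-oxo-2H-chromen-6-yl]-4-hydroxy-6-methyl-2-oxo-2H-pyran-5-carboxylate | COC(=O)c1c(O)c(-c2c(OCc3ccccc3)cc3oc(=O)cc(OC)c3c2C)c(=O)oc1C | intermediate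
12 | methyl 4-acetoxy-3-[7-(benzyloxy)-4-methoxy-5-methyl-2-oxo-2H-chromen-6-yl]-6-methyl-2-oxo-2H-pyran-5-carboxylate | COC(=O)c1c(OC(C)=O)c(-c2c(OCc3ccccc3)cc3oc(=O)cc(OC)c3c2C)c(=O)oc1C | intermediate
13 | chloroacetaldehyde dimethyl acetal | COC(CCl)OC | starting material
14 | sodium methoxyethynide (not isolated) | [Na+].[C-]#COC | intermediate
15 | methoxyethyne | COC#C | intermediate
16 | methyl 8-acetoxy-4-[7-(benzyloxy)-4-methoxy-5-methyl-2-oxo-2H-chromen-6-yl]-5-methoxy-1-methyl-3-oxo-2-oxabicyclo[2.2.2]octa-5,7-diene-7-carboxylate (racemic, one enantiomer drawn; the bridgeheads are tied to each other by the bicycle; not isolated) | O=C1O[C@]2(C)C=C(OC)[C@@]1(c3c(OCc4ccccc4)cc4oc(=O)cc(OC)c4c3C)C(OC(C)=O)=C2C(=O)OC | intermediate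
17 | methyl 2-acetoxy-3-[7-(benzyloxy)-4-methoxy-5-methyl-2-oxo-2H-chromen-6-yl]-4-methoxy-6-methylbenzoate | COC(=O)c1c(C)cc(OC)c(-c2c(OCc3ccccc3)cc3oc(=O)cc(OC)c3c2C)c1OC(C)=O | intermediate
18 | methyl 3-[7-(benzyloxy)-4-methoxy-5-methyl-2-oxo-2H-chromen-6-yl]-2-hydroxy-4-methoxy-6-methylbenzoate | COC(=O)c1c(C)cc(OC)c(-c2c(OCc3ccccc3)cc3oc(=O)cc(OC)c3c2C)c1O | intermediate
19 | methyl 3-[7-(benzyloxy)-4-methoxy-5-methyl-2-oxo-2H-chromen-6-yl]-4-methoxy-6-methyl-2-{[(triphenylphosphoranylidene)acetyl]oxy}benzoate (acyl ylide, not isolated) | COC(=O)c1c(C)cc(OC)c(-c2c(OCc3ccccc3)cc3oc(=O)cc(OC)c3c2C)c1OC(=O)C=P(c1ccccc1)(c1ccccc1)c1ccccc1 | intermediate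
20 | 7'-(benzyloxy)-4,4',7-trimethoxy-5,5'-dimethyl-2H,2'H-[8,6'-bichromene]-2,2'-dione | COc1cc(C)c2c(OC)cc(=O)oc2c1-c1c(OCc2ccccc2)cc2oc(=O)cc(OC)c2c1C | intermediate
21 | 7'-hydroxy-4,4',7-trimethoxy-5,5'-dimethyl-2H,2'H-[8,6'-bichromene]-2,2'-dione | COc1cc(C)c2c(OC)cc(=O)oc2c1-c1c(O)cc2oc(=O)cc(OC)c2c1C | target

Total step count: 12.
Longest linear sequence: 10 steps (from 4 through steps 2–7 and 9–12 to 21).

Steps most likely to fail

Step 9. The cycloaddition may be too slow at two fully substituted diene termini, so that thermal oligomerisation of the ynol ether uses up the dienophile first. Raising the pressure to about 12 kbar would be the first adjustment. The fallback sets out from 12 and comes back at 17. It replaces the alkyne by the more nucleophilic and thermally robust alkyne equivalent 1,1-dimethoxyethene (C=C(OC)OC, commercial, large excess, mesitylene, sealed vessel, 140 °C). The polarity-matched [4+2] addition should give the saturated-bridge bridged lactone F1, which loses CO2 to the dimethoxycyclohexadiene F2. F2 then aromatises to 17 by 1,2-elimination of methanol, which the excess ketene acetal scavenges so that the acetate of 12 is not methanolysed.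

Step 6. The tin–lead exchange may stall at the doubly ortho-substituted carbon, or acetoxylation of the pyrone enolate by unconsumed lead tetraacetate may outrun the ligand coupling. The fallback is a Suzuki–Miyaura coupling that sets out from 8 and 3 and comes back at 11.
- Iodide 8 would be converted by Miyaura borylation (B2pin2, PdCl2(dppf), KOAc, dioxane, 90 °C) into the pinacol boronate F3.
- Pyrone 3 would be iodinated at C3 (NIS, MeCN, rt) to the 3-iodo-4-hydroxypyrone F4.
- F4 would be capped (MOMCl, iPr2NEt, CH2Cl2, 0 °C) as the methoxymethyl ether F5.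
- Coupling of F3 with F5 (Pd(OAc)2, SPhos, K3PO4, toluene, 90 °C) should give the 3-aryl-4-(methoxymethoxy)pyrone F6.
- CF3CO2H in wet CH2Cl2 would then free the vinylogous acid 11.

Step 3. Site selectivity of the iodination may be incomplete, with attack between the two oxygens beside the wanted position, or a second iodination may occur. The fallback sets out from 4 and comes back at 6.
- Both hydroxyl groups would be benzylated (BnBr in excess, K2CO3, DMF, 60 °C) to the dibenzyl ether F7, in which the site between two benzyloxy groups is closed sterically.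
- Iodination (NIS, CF3CO2H, MeCN) should then give only the iodo dibenzyl ether F8.
- BCl3 (1.0 equiv, CH2Cl2, −78 °C), held in a chelate between the ester carbonyl and the neighbouring ether oxygen, would cleave just that benzyl group to return 6.

Further compounds
F1 | step 9 | methyl 8-acetoxy-4-[7-(benzyloxy)-4-methoxy-5-methyl-2-oxo-2H-chromen-6-yl]-5,5-dimethoxy-1-methyl-3-oxo-2-oxabicyclo[2.2.2]oct-7-ene-7-carboxylate (racemic, one enantiomer drawn) | O=C1O[C@]2(C)CC(OC)(OC)[C@@]1(c3c(OCc4ccccc4)cc4oc(=O)cc(OC)c4c3C)C(OC(C)=O)=C2C(=O)OC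
F2 | step 9 | methyl 6-acetoxy-5-[7-(benzyloxy)-4-methoxy-5-methyl-2-oxo-2H-chromen-6-yl]-4,4-dimethoxy-2-methylcyclohexa-1,5-diene-1-carboxylate | COC(=O)C1=C(C)CC(OC)(OC)C(c2c(OCc3ccccc3)cc3oc(=O)cc(OC)c3c2C)=C1OC(C)=O
F3 | step 6 | 7-(benzyloxy)-4-methoxy-5-methyl-6-(4,4,5,5-tetramethyl-1,3,2-dioxaborolan-2-yl)-2H-chromen-2-one | CC1(C)OB(OC1(C)C)c1c(OCc2ccccc2)cc2oc(=O)cc(OC)c2c1C
F4 | step 6 | methyl 4-hydroxy-3-iodo-6-methyl-2-oxo-2H-pyran-5-carboxylate | COC(=O)c1c(O)c(I)c(=O)oc1C
F5 | step 6 | methyl 3-iodo-4-(methoxymethoxy)-6-methyl-2-oxo-2H-pyran-5-carboxylate | COCOc1c(I)c(=O)oc(C)c1C(=O)OC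
F6 | step 6 | methyl 3-[7-(benzyloxy)-4-methoxy-5-methyl-2-oxo-2H-chromen-6-yl]-4-(methoxymethoxy)-6-methyl-2-oxo-2H-pyran-5-carboxylate | COCOc1c(C(=O)OC)c(C)oc(=O)c1-c1c(OCc2ccccc2)cc2oc(=O)cc(OC)c2c1C
F7 | step 3 | methyl 2,4-bis(benzyloxy)-6-methylbenzoate | COC(=O)c1c(C)cc(OCc2ccccc2)cc1OCc1ccccc1
F8 | step 3 | methyl 4,6-bis(benzyloxy)-3-iodo-2-methylbenzoate | COC(=O)c1c(C)c(I)c(OCc2ccccc2)cc1OCc1ccccc1
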